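Two flasks cannot both be short of free base when one holds 1.8 equiv and the other 3.2 equiv, yet both keep the same electrophile.

| flask | electrophile | nucleophile | free base | remark | time |
|---|---|---|---|---|---|
| dusk | 0.30 M | 1.1 equiv | 1.8 equiv | run made earlier |  |
| midnight | 0.30 M | 1.1 equiv | 3.2 equiv | run made earlier |  |
| north-east | 0.30 M | 1.10 equiv | 1.50 equiv |  | 2.5 d |
| south-east | 0.30 M | 1.10 equiv | 2.00 equiv |  | 2.5 d |

- dusk (time / d: electrophile / %, target / %): 0.208: 87.9, 11.9; 0.333: 82.9, 16.5; 0.500: 76.8, 21.7; 0.833: 69.0, 28.7; 1.67: 56.9, 37.7; 2.50: 50.2, 41.2
- midnight (time / d: electrophile / %, target / %): 0.208: 88.0, 11.6; 0.333: 82.8, 17.3; 0.500: 77.5, 22.2; 0.833: 69.9, 28.7; 1.67: 57.1, 37.8; 2.50: 50.3, 41.6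

(scatter of a reading: 0.3 percentage points)

- the numbers in the tables scatter by 0.3 percentage points (one standard deviation)

- part of the electrophile that has reacted at the end, north-east
- part of the electrophile that has reacted at the end, south-east
- what raising the equivalents of free base from its lowest to its highest value here does to the part of the electrophile that has reacted (changes below 5 percentage points count as none) (it rises / no change / it falls)

The electrophile is the smaller charge, the limiting reagent by the recipe, so I keep its balance as fractions of that charge. At 2.50 d, dusk leaves 50.2% and midnight 50.3%, a gap of 0.1 percentage points, less than the scatter of 0.3 points. So I take 49.8% reacted from dusk, the run nearest in free base to both new flasks. Now suppose that each reacted electrophile takes one free base. The share of the base charge so taken is 33.2% in north-east; I call it the base claim, electrophile reacted over free base charged. South-east has 24.9%, dusk 27.7%, midnight 15.6%.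

The weak link is north-east, whose claim is higher than dusk's, so it lies outside the tested runs. I reforge it with a straight line: the uncertainty of the two readings' difference, scaled down to the step from 1.8 equiv to 1.50 equiv, is 0.091 points. I commit to 49.8% for both flasks, so no change. The forecast gives 49.7% (46.5% to 51%) for north-east, where mine stands at 49.8%, and 49.8% (48.8% to 50.8%) for south-east, with no change: “so base should still be in excess”.

The flasks give 49.7% in north-east and 49.8% in south-east, no change, a change of 0.054 points.

    electrophile + target → side product (k = 0.0120 M⁻¹ h⁻¹)
    free base ⇌ dormant form (K = 1.40, k = 0.0210 h⁻¹)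
    acid set free + free base ⇌ salt of the base, settled at all times (K = 3200 M⁻¹)
    2 nucleophile → homo dimer (k = 0.0660 M⁻¹ h⁻¹)
    nucleophile + acid set free ⇌ protonated nucleophile, settled at all times (K = 130 M⁻¹)
    electrophile + nucleophile → acid set free + target (k = 0.0890 M⁻¹ h⁻¹)

In north-east, 31.3% of the charged free base is still free at the end, and the step into the dormant form makes no difference to the answer. The salt of the base holds 30.0% of the base charge there, less than the claim.

A neighbour of north-east, the same flask with 0.440 equiv of nucleophile, has 28.4% of its electrophile reacted at the end, so its claim is 19.0%. The computed salt of the base there holds 17.0% of the base charge, less again.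

The data come from a simulation for substances that don't exist; noise was put on by code.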